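## Structural features

The target is a trans-fused hydroazulene (daucane skeleton) in which a cyclopentane (C1–C5) and a cycloheptane (C1, C5–C10) share the C1–C5 bond; the locants used throughout are C1 = ring-fusion C–CH3, C2/C3 = CH2, C4 = C(OH)(i-Pr), C5 = ring-fusion CH, C6 = CH–O–aroyl, C7 = CH2, C8 = C(OH)CH3, C9 = CHOH, C10 = CH2, and the configuration is (1R,4R,5S,6S,8S,9S). C4, C5 and C6 are contiguous and C5 also carries the quaternary C1; H-5, O-6 and O-9 lie on one face (called upper below), while C1–CH3, O-4 and O-8 lie on the lower face, so the 8,9-diol is trans and is insulated from the rest by the C7 and C10 methylenes. Fragile points are the 4-hydroxybenzoate (acyl transfer, phenol oxidation), the tertiary carbinols C4 and C8 (elimination), the 8,9-diol (pinacol shift in strong acid) and, in any intermediate with a C6 ketone, the C4 carbinol (retro-aldol) and C5 (epimerisation). The real difficulty is the quaternary C1 next to the fully substituted C4/C5 region, together with oxygen on three carbons of a flexible seven-membered ring, each on a defined face. The key step exploits the fact that O-6 and the C9 oxygen are 1,4-related across C7–C8 while C1–C10 closes the ring on the other side: O–C6–C5=C1 and C10=C9–O form an allyl vinyl ether that is already tied into an oxolane (O, C6, C7, C8, C9), so a [3,3] shift makes C1–C10, breaks C6–O and leaves C9=O and C5=C6 at the carbons the target oxidises. C1 with its methyl, C2, C3 and C4 with hydroxyl and isopropyl map onto (S)-terpinen-4-ol after ring contraction, so C4 is bought and never becomes a reaction centre.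

## Logic of the disconnections

26 ⇒ 25. The phenolic O–H is traded for O–CH2Ph. A free phenol would compete in the acylation and the oxidation; benzyl leaves by neutral hydrogenolysis once nothing reducible is left. The last step then touches no stereocentre. Demand: 25 must hold no alkene or epoxide.

25 ⇒ 24. The C8–OH bond is cut, with O-9 returned to an epoxide. O-8 and O-9 are anti and C8 is tertiary, so water opening at C8 with inversion maps an (8R,9S)-epoxide onto the (8S,9S)-diol. Two carbinol centres become one face-selective event. Demand: anti attack at C8 only, without cation rearrangement.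

24 ⇒ 22 + 23. The ester C(=O)–O6 bond is cut. It is the only convergent bond, and acylating after epoxidation keeps the C6 hydroxyl free as a directing group. Gain: the aromatic part is bought. Demand: acylation of a hindered secondary alcohol in the presence of the tertiary C4 alcohol and an epoxide.

22 ⇒ 21. Both epoxide C–O bonds are cut. The C6 hydroxyl is homoallylic to C8=C9 and sits on the face where the oxygen is needed, which is also the face away from C1–CH3. Two stereocentres disappear. Demand: oxygen delivery syn to O-6.

21 ⇒ 20 ⇒ 19. C9–H is returned to C9–OSO2CF3 and O4–H to O4–Si. The triflate locks the alkene between C8 and C9 and tolerates borane; the silyl group is needed only until C5 is set. C9 goes back to the carbonyl oxidation level. Demand: reduction without alkene migration, and desilylation that spares the triflate.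

19 ⇒ 17. C5–H and C6–O are cut as a syn addition across C5=C6. H-5 and O-6 are cis, which is the signature of hydroboration–oxidation with boron on the less substituted C6. Two stereocentres and the trans fusion come from one alkene. Demand: attack on the upper face, and no reaction at the vinyl triflate.

17 ⇒ 15 ⇒ 13. The C9–O(triflyl) bond is returned to C9=O and the C8–CH3 bond is cut. The C9 carbonyl activates C8 for both operations. Gain: a plain ketone. Demand: enolisation toward C8 rather than C10, first under kinetic and then under thermodynamic control.

13 ⇒ 12 (key). C1–C10 is cut and C6–O is re-formed. C9=O and C5=C6 in 13 are a Claisen retron. The seven-membered carbocycle and the quaternary C1 are exchanged for a five-membered oxacycle and a secondary carbinol carbon. Demand: a boat-like transition state, configurational purity at C6 and acid-free handling.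

12 ⇒ 11. C9=CH2 is returned to C9=O. Carbonyl methylenation is the standard entry to such enol ethers, and 11 is a stable, storable compound. Demand: a methylenating agent that is neither acidic nor strongly basic.

11 ⇒ 9 ⇒ 7. The C9 oxidation level is lowered to CH2OH and then the C9–O bond is cut to a terminal alkene. A 1,4-diol lactonises oxidatively under near-neutral conditions, and a terminal alkene is hydroborated selectively. The three-carbon arm becomes an allyl group. Demand: primary over allylic secondary alcohol, terminal over ring alkene.

7 ⇒ 5. The C6–C7 bond is cut next to the carbinol. Allyl addition to an aldehyde sets C6 by reagent control; it is the only stereocentre that is neither bought nor relayed. Demand: Si-face delivery whatever the bias of C4.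

5 ⇒ 2 ⇒ 1. The C5=C1 bond is cut (aldol condensation), the cleaved ring alkene is re-joined, and finally the O–Si bond is cut. This is a ring contraction of a cyclohexene that leaves C4 and its substituents untouched. Demand: the aldehyde enamine must attack the ketone and must not expel the β-silyloxy group.

## Other disconnections considered

Alternative 1: The cut is C5–C1 and C5–C6, both ring bonds of the ring-fusion methine, so that the seven-membered ring reverts to a benzene ring and C5 to a carbene carbon. In the forward sense Cu(MeCN)4PF6 (monovalent copper) with 2,2'-isopropylidenebis[(4S)-4-tert-butyl-2-oxazoline] would turn diazoketone A2 into a copper carbenoid that cyclopropanates the ipso/ortho bond of the arene; the norcaradiene would open to the cycloheptatriene of azulenone A1 (intramolecular Buchner reaction).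
- In favour: it is catalytic, both rings and C5 come from a flat arene in one step, and the C8 methyl and the C9 oxygen (as an enol ether) are already in place. On these two substituents and on step count to a bicyclic intermediate it is better than the chosen plan, which adds the C8 methyl after the key step.
- Against: A1 holds one of six stereocentres, and that one is a doubly allylic α-keto methine open to epimerisation and 1,5-hydrogen shifts. C1 lacks its methyl and would need conjugate methylation at a fully substituted triene terminus. C4 would need a face-selective isopropyl addition to an enolisable ketone. The triene would need regioselective redox editing at C6, C7 and C10. The carbenoid must also choose between the two ortho positions of A2.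
- Comparison: structurally it postpones the hard centres C1 and C4. Mechanistically its induction rests on ligand control, where the chosen plan buys C4 and relays a carbinol configuration through a concerted shift. In total step count it would not be expected to be shorter once the triene is edited.

Alternative 2: The cut is C1–CH3 and C4–C5. Cu(OTf)2 with a chiral N-heterocyclic carbene ligand would transfer methyl from Me2Zn to the β-carbon (C1) of enone A4, and the zinc enolate at C5 would add to the side-chain isopropyl ketone to give hydroxy ketone A3 (conjugate addition–aldol cascade).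
- In favour: C1, C4, C5, the five-membered ring and the trans fusion come from an achiral precursor in one catalytic step. C5 is set directly, which is better than the chosen plan, where C5 depends on a face-selective hydroboration. The way to the carbinol-bearing core is the shortest of the four plans, and the C6 ketone is placed for a reduction directed by the C4 hydroxyl.
- Against: C7–C10 arrive as four bare methylenes, so the C8 methyl and the 8,9-diol would have to be introduced far from the only handle (C6=O). A3 is a β-hydroxy ketone, open to retro-aldol cleavage and C5 epimerisation. The facial outcome of the aldol at C4 (isopropyl against chain) is not assured.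
- Comparison: structurally the chosen plan leaves functionality on both flanks of the seven-membered ring (C9=O and C5=C6). Mechanistically both create the quaternary C1 with absolute control, here by catalyst, there by chirality transfer. In step economy alternative 2 is ahead up to A3 and would fall behind after it.

Alternative 3: The cut is C1–C5 and C6–C7. [Rh(CO)2Cl]2 (monovalent rhodium) would couple the alkyne (C5≡C6) of enyne A6 with its siloxy vinylcyclopropane by oxidative cyclisation, cyclopropane cleavage and reductive elimination, closing both rings to siloxy diene A5.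
- In favour: both rings form in one catalytic step, a better ring-forming economy than the chosen plan, which builds them in separate operations. A5 has the C9 oxygen and the C5=C6 alkene, the same pattern as 13, so on post-key-step functionality it is the equal of the chosen plan and the same endgame would apply.
- Against: the alkene terminus that becomes C1 is 1,1-disubstituted, which retards this cycloaddition. The C1 configuration would have to be induced by C4 across the forming five-membered ring, a relay of uncertain sense. C4 of A6 is a tertiary propargylic carbinol that would need an enantioselective alkynylation of a dialkyl ketone. The enol ether of A5 points to C10 and not to C8, where the methyl must go.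
- Comparison: structurally it reaches the same bicycle. Mechanistically the chosen plan fixes C1 by a stereospecific suprafacial shift from a reagent-set carbinol and buys C4. In step count the gain in ring formation would be offset by the asymmetric synthesis of A6.

Key step: step 7

Remark on supply: (S)-(+)-terpinen-4-ol is assumed to be purchasable in high enantiomeric purity; the carbinol carbon is never a reaction centre, so its purity carries through unchanged.

Remark on descriptors: the carbinol carbon is S in 1–4 and R from 5 onward although nothing changes in space, because the ring carbon that becomes olefinic then outranks isopropyl. The cyclopentenyl centre of 12 is therefore (R); a name with (S) at that centre would be wrong, while (S) at the oxolane carbon is correct.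

Remark on the precursor: 12 keeps its skeleton and its triethylsilyl ether. The change is in how it is reached: C6 is set by asymmetric allylation and the lactone carbon by oxidative lactonisation, so that no acid touches the doubly activated allylic C6–O bond, and 12 is kept amine-buffered.

Step 1
Reactants: 1 (S)-terpinen-4-ol
Product: 2 (1S)-4-methyl-1-(propan-2-yl)-1-(triethylsilyloxy)cyclohex-3-ene
Conditions: Et3SiOTf, 2,6-lutidine, CH2Cl2, 0 °C to rt
Reagents that add atoms: triethylsilyl trifluoromethanesulfonate, CC[Si](CC)(CC)OS(=O)(=O)C(F)(F)F
Why: Silyl triflate silylation of a hindered tertiary alcohol; the ether prevents hemiketal formation and retro-aldol cleavage after ozonolysis and later blocks the lower face next to C5.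

Step 2
Reactants: 2 (1S)-4-methyl-1-(propan-2-yl)-1-(triethylsilyloxy)cyclohex-3-ene
Product: 5 (5R)-2-methyl-5-(propan-2-yl)-5-(triethylsilyloxy)cyclopent-1-ene-1-carbaldehyde, via ozonide 3 (not isolated), via keto aldehyde 4 (not isolated)
Conditions: O3, CH2Cl2, −78 °C; Me2S, −78 °C to rt; then piperidine (0.3 equiv), AcOH (0.3 equiv), rt
Reagents that add atoms: ozone, [O-][O+]=O
Why: Ozonolysis with reductive work-up, then an amine-catalysed intramolecular aldol condensation in which the piperidine enamine of the aldehyde attacks the methyl ketone (five-membered ring closure) and dehydration gives the tetrasubstituted enal; the ketone-enol mode that would lead to an acetylcyclopentene is disfavoured under enamine catalysis. C4 is untouched and only its descriptor changes.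

Step 3
Reactants: 5 (5R)-2-methyl-5-(propan-2-yl)-5-(triethylsilyloxy)cyclopent-1-ene-1-carbaldehyde
Product: 7 (1S)-1-[(5R)-2-methyl-5-(propan-2-yl)-5-(triethylsilyloxy)cyclopent-1-en-1-yl]but-3-en-1-ol, via borinate ester 6 (not isolated)
Conditions: (−)-Ipc2BOMe, CH2=CHCH2MgBr, Et2O, 0 °C; then 5, −78 °C; NaOH (3 M), H2O2 (30%), 0 °C to rt
Reagents that add atoms: allylmagnesium bromide, C=CC[Mg]Br
Why: Brown asymmetric allylboration through a closed chair transition state; the reagent derived from (+)-α-pinene adds allyl to the Si face of the aldehyde, which sets (S)-C6, and reagent control should override the bias of the C4 centre.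

Step 4
Reactants: 7 (1S)-1-[(5R)-2-methyl-5-(propan-2-yl)-5-(triethylsilyloxy)cyclopent-1-en-1-yl]but-3-en-1-ol
Product: 9 (4S)-4-[(5R)-2-methyl-5-(propan-2-yl)-5-(triethylsilyloxy)cyclopent-1-en-1-yl]butane-1,4-diol, via bis-boryl adduct 8 (not isolated)
Conditions: 9-BBN (2.5 equiv), THF, 0 °C to rt; NaOH (3 M), H2O2 (30%), 0 °C
Reagents that add atoms: hydrogen peroxide, OO
Why: Anti-Markovnikov hydroboration–oxidation; 9-BBN adds to the monosubstituted alkene only, the tetrasubstituted ring alkene is too hindered, and the C6 hydroxyl is merely borylated and released on work-up.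

Step 5
Reactants: 9 (4S)-4-[(5R)-2-methyl-5-(propan-2-yl)-5-(triethylsilyloxy)cyclopent-1-en-1-yl]butane-1,4-diol
Product: 11 (5S)-5-[(5R)-2-methyl-5-(propan-2-yl)-5-(triethylsilyloxy)cyclopent-1-en-1-yl]oxolan-2-one, via lactol 10 (not isolated)
Conditions: TEMPO (0.2 equiv), PhI(OAc)2 (2.5 equiv), CH2Cl2, rt
Reagents that add atoms: none
Why: Oxoammonium oxidation is selective for the primary alcohol; the aldehyde closes with the C6 hydroxyl to the five-membered lactol, which is oxidised on to the γ-lactone, so the hindered allylic C6 carbinol is never oxidised and keeps its configuration. The medium stays near neutral, which protects the allylic C6–O bond.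

Step 6
Reactants: 11 (5S)-5-[(5R)-2-methyl-5-(propan-2-yl)-5-(triethylsilyloxy)cyclopent-1-en-1-yl]oxolan-2-one
Product: 12 (5S)-2-methylidene-5-[(5R)-2-methyl-5-(propan-2-yl)-5-(triethylsilyloxy)cyclopent-1-en-1-yl]oxolane
Conditions: Cp2TiMe2 (2.5 equiv), toluene, 65 °C, dark; filtration through basic Al2O3 (1% Et3N in eluent)
Reagents that add atoms: dimethyltitanocene, C[Ti](C)(C1C=CC=C1)C1C=CC=C1
Why: Petasis methylenation: Cp2Ti=CH2 formed on heating adds to the lactone carbonyl and the oxatitanacyclobutane collapses to the exocyclic enol ether; the reagent is neither acidic nor strongly basic, and the product is kept over base because acid would move the double bond into the ring.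

Step 7
Reactants: 12 (5S)-2-methylidene-5-[(5R)-2-methyl-5-(propan-2-yl)-5-(triethylsilyloxy)cyclopent-1-en-1-yl]oxolane
Product: 13 (3R,8aR)-8a-methyl-3-(propan-2-yl)-3-(triethylsilyloxy)-2,3,5,6,8,8a-hexahydroazulen-7(1H)-one
Conditions: toluene (degassed, 0.02 M), Et3N (5 mol%), base-washed sealed tube, 185 °C
Reagents that add atoms: none
Why: This is a thermal Claisen rearrangement of an allyl vinyl ether whose O–C9=C10 unit and C6 are tied into the oxolane; the closest known reaction type is the Claisen ring expansion of 2-methylidene-5-vinyloxolanes to cyclohept-4-enones. Because C7–C8 bridges C6 and C9, the six reacting atoms O–C6–C5=C1···C10=C9 can meet only through a boat-like transition state, in which C1–C10 forms as C6–O breaks in one concerted suprafacial event. The seven-membered carbocycle (C1, C10, C9, C8, C7, C6, C5) is therefore closed by pericyclic ring enlargement of the five-membered oxacycle and not by exo or endo attack of a chain, and the tether forces C7 cis to C1 so that the new C5=C6 alkene is the cis-cycloheptene. The single new stereocentre C1 is controlled by C6: with C7 held cis to C1, the C6–O bond of the (S)-carbinol lies over one face of the cyclopentene only, and C10 must bond to that same face, which gives (R)-C1. That face carries the C4 isopropyl group and not the bulkier silyl ether, so the protecting group does not obstruct the array. The step needs the [3,3] shift to outrun acid-triggered migration of the exocyclic double bond into the ring and heterolysis of the doubly stabilised allylic C6–O bond; an amine-buffered, non-polar medium and base-washed glass secure this. The fully substituted C1 terminus raises the barrier, hence the high temperature.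

Step 8
Reactants: 13 (3R,8aR)-8a-methyl-3-(propan-2-yl)-3-(triethylsilyloxy)-2,3,5,6,8,8a-hexahydroazulen-7(1H)-one
Product: 15 8-methyl ketone (13 with CH3 on C8; C8 epimers; 1R,4R), via lithium enolate 14 (not isolated)
Conditions: LiN(iPr)2, THF, −78 °C; MeI, −78 to −20 °C
Reagents that add atoms: iodomethane, CI
Why: Kinetic enolate alkylation: LiN(iPr)2 removes a proton from the unhindered C8 methylene in preference to the neopentyl C10 methylene next to quaternary C1, and iodomethane alkylates C8; the new centre is left as a mixture because it becomes sp2 in the next step.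

Step 9
Reactants: 15 8-methyl ketone (C8 epimers; 1R,4R)
Product: 17 enol triflate (C8(CH3)=C9–OSO2CF3 with C5=C6 and C4–OSiEt3; 1R,4R), via lithium enolate 16 (not isolated)
Conditions: LiN(SiMe3)2 (0.95 equiv), THF, −78 °C to rt; PhNTf2, 0 °C to rt
Reagents that add atoms: N-phenylbis(trifluoromethanesulfonimide), FC(F)(F)S(=O)(=O)N(c1ccccc1)S(=O)(=O)C(F)(F)F
Why: With slightly less than one equivalent of base the enolates equilibrate by proton exchange with residual ketone to the more substituted C8=C9 enolate, which PhNTf2 traps on oxygen (enol triflate formation).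

Step 10
Reactants: 17 enol triflate (1R,4R)
Product: 19 C6 alcohol (H-5 and 6-OH on the upper face; C4–OSiEt3; C8(CH3)=C9–OSO2CF3; 1R,4R,5S,6S), via alkylborane 18 (not isolated)
Conditions: BH3·THF (3 equiv), THF, 0 °C to rt; NaBO3·4H2O, H2O, rt
Reagents that add atoms: sodium perborate, [Na+].[O-]OB=O
Why: Syn hydroboration–oxidation of the trisubstituted C5=C6 alkene with boron on C6; attack from the face opposite the angular C1 methyl and the C4 silyl ether (the sense known for Δ5 olefins of steroids with an angular methyl) places H-5 and O-6 on the upper face and so sets C5 (trans fusion) and C6 together. The tetrasubstituted, electron-poor vinyl triflate does not add borane, and perborate oxidises the C–B bond with retention without hydrolysing the triflate.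

Step 11
Reactants: 19 C6 alcohol (1R,4R,5S,6S)
Product: 20 4,6-diol enol triflate (19 without the silyl group; 1R,4R,5S,6S)
Conditions: HF·pyridine, pyridine, THF, 0 °C to rt
Reagents that add atoms: none
Why: Fluoride-driven cleavage of the tertiary triethylsilyl ether under buffered conditions; the vinyl triflate and the secondary alcohol are inert to HF·pyridine.

Step 12
Reactants: 20 4,6-diol enol triflate (1R,4R,5S,6S)
Product: 21 (3R,3aS,4S,8aR)-6,8a-dimethyl-3-(propan-2-yl)-1,2,3,3a,4,5,8,8a-octahydroazulene-3,4-diol
Conditions: Pd(OAc)2 (5 mol%), PPh3 (10 mol%), HCO2H, n-Bu3N, DMF, 60 °C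
Reagents that add atoms: none
Why: Palladium-catalysed formate reduction of a vinyl triflate: oxidative addition to zerovalent palladium, formate exchange, loss of CO2 and C–H reductive elimination; the double bond stays at C8=C9 and free hydroxyls are tolerated. Compound 21 has the constitution and relative configuration of jaeschkeanadiol.

Step 13
Reactants: 21 (3R,3aS,4S,8aR)-6,8a-dimethyl-3-(propan-2-yl)-1,2,3,3a,4,5,8,8a-octahydroazulene-3,4-diol
Product: 22 8,9-epoxide of 21 (oxygen on the upper face; 1R,4R,5S,6S,8R,9S)
Conditions: VO(acac)2 (5 mol%), t-BuOOH, CH2Cl2, 0 °C to rt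
Reagents that add atoms: tert-butyl hydroperoxide, CC(C)(C)OO
Why: Hydroxyl-directed epoxidation: the vanadium alkylperoxide bound to the homoallylic C6 hydroxyl delivers oxygen to the upper face of C8=C9, which is also the face away from the angular methyl, so direction and sterics agree.

Step 14
Reactants: 22 8,9-epoxide (1R,4R,5S,6S,8R,9S); 23 4-(benzyloxy)benzoyl chloride
Product: 24 6-O-[4-(benzyloxy)benzoyl] epoxide (1R,4R,5S,6S,8R,9S)
Conditions: Et3N, DMAP (0.2 equiv), CH2Cl2, 0 °C to rt
Reagents that add atoms: none
Why: DMAP-catalysed acylation of the secondary C6 alcohol by an acid chloride; the tertiary C4 alcohol does not acylate under these conditions and the amine buffer keeps the epoxide closed.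

Step 15
Reactants: 24 6-O-[4-(benzyloxy)benzoyl] epoxide (1R,4R,5S,6S,8R,9S)
Product: 25 benzyl ether of the target (4,8,9-triol 6-[4-(benzyloxy)benzoate]; 1R,4R,5S,6S,8S,9S)
Conditions: HClO4 (0.5 M aq.), THF, 0 °C
Reagents that add atoms: water, O
Why: Acid-catalysed epoxide hydrolysis: the protonated epoxide opens at tertiary C8, where positive charge is best carried, and water enters from the lower face anti to the leaving oxygen, so C8 inverts (R to S) while C9 keeps its oxygen and configuration, giving the trans-diol. The C6 ester sits on the upper face and cannot reach the backside of C8, and the trans ring fusion holds O-4 away from it.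

Step 16
Reactants: 25 benzyl ether of the target (1R,4R,5S,6S,8S,9S)
Product: 26 (3R,3aS,4S,6S,7S,8aR)-3,6,7-trihydroxy-6,8a-dimethyl-3-(propan-2-yl)decahydroazulen-4-yl 4-hydroxybenzoate
Conditions: H2 (1 atm), Pd/C (10%), EtOAc, rt
Reagents that add atoms: none
Why: Hydrogenolysis of the benzyl aryl ether over Pd/C; no alkene or epoxide remains and the C6–O ester bond is not benzylic.

## Compound list

1 | (S)-terpinen-4-ol, (1S)-4-methyl-1-(propan-2-yl)cyclohex-3-en-1-ol | CC(C)[C@]1(O)CCC(C)=CC1 | starting material
2 | (1S)-4-methyl-1-(propan-2-yl)-1-(triethylsilyloxy)cyclohex-3-ene | CC(C)[C@]1(O[Si](CC)(CC)CC)CCC(C)=CC1 | intermediate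
3 | ozonide of 2 (1,2,4-trioxolane across the former ring alkene; new centres undefined) | CC(C)[C@]1(O[Si](CC)(CC)CC)CCC2(C)OOC(C1)O2 | intermediate
4 | (3S)-6-oxo-3-(propan-2-yl)-3-(triethylsilyloxy)heptanal | CC(C)[C@@](O[Si](CC)(CC)CC)(CC=O)CCC(C)=O | intermediate
5 | (5R)-2-methyl-5-(propan-2-yl)-5-(triethylsilyloxy)cyclopent-1-ene-1-carbaldehyde | CC(C)[C@]1(O[Si](CC)(CC)CC)CCC(C)=C1C=O | intermediate
6 | diisopinocampheylborinate ester of 7 (O–B(Ipc)2 on C6) | CC(C)[C@]1(O[Si](CC)(CC)CC)CCC(C)=C1[C@@H](OB([C@@H]2C[C@@H]3C[C@H]([C@H]2C)C3(C)C)[C@@H]4C[C@@H]5C[C@H]([C@H]4C)C5(C)C)CC=C | intermediate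
7 | (1S)-1-[(5R)-2-methyl-5-(propan-2-yl)-5-(triethylsilyloxy)cyclopent-1-en-1-yl]but-3-en-1-ol | CC(C)[C@]1(O[Si](CC)(CC)CC)CCC(C)=C1[C@@H](O)CC=C | intermediate
8 | bis(9-BBN) adduct of 7 (boron on O-6 and on the terminal carbon) | CC(C)[C@]1(O[Si](CC)(CC)CC)CCC(C)=C1[C@@H](OB2C3CCCC2CCC3)CCCB4C5CCCC4CCC5 | intermediate
9 | (4S)-4-[(5R)-2-methyl-5-(propan-2-yl)-5-(triethylsilyloxy)cyclopent-1-en-1-yl]butane-1,4-diol | CC(C)[C@]1(O[Si](CC)(CC)CC)CCC(C)=C1[C@@H](O)CCCO | intermediate
10 | (5S)-5-[(5R)-2-methyl-5-(propan-2-yl)-5-(triethylsilyloxy)cyclopent-1-en-1-yl]oxolan-2-ol (anomers) | CC(C)[C@]1(O[Si](CC)(CC)CC)CCC(C)=C1[C@@H]2CCC(O)O2 | intermediate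
11 | (5S)-5-[(5R)-2-methyl-5-(propan-2-yl)-5-(triethylsilyloxy)cyclopent-1-en-1-yl]oxolan-2-one | CC(C)[C@]1(O[Si](CC)(CC)CC)CCC(C)=C1[C@@H]2CCC(=O)O2 | intermediate
12 | (5S)-2-methylidene-5-[(5R)-2-methyl-5-(propan-2-yl)-5-(triethylsilyloxy)cyclopent-1-en-1-yl]oxolane | CC(C)[C@]1(O[Si](CC)(CC)CC)CCC(C)=C1[C@@H]2CCC(=C)O2 | intermediate
13 | (3R,8aR)-8a-methyl-3-(propan-2-yl)-3-(triethylsilyloxy)-2,3,5,6,8,8a-hexahydroazulen-7(1H)-one (C9 ketone, C5=C6; 1R,4R) | CC(C)[C@]1(O[Si](CC)(CC)CC)CC[C@]2(C)CC(=O)CCC=C21 | intermediate
14 | lithium C8=C9 enolate of 13 | CC(C)[C@]1(O[Si](CC)(CC)CC)CC[C@]2(C)CC(O[Li])=CCC=C21 | intermediate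
15 | 8-methyl ketone (13 with CH3 on C8; C8 epimers) | CC(C)[C@]1(O[Si](CC)(CC)CC)CC[C@]2(C)CC(=O)C(C)CC=C21 | intermediate
16 | lithium C8=C9 enolate of 15 (tetrasubstituted) | CC(C)[C@]1(O[Si](CC)(CC)CC)CC[C@]2(C)CC(O[Li])=C(C)CC=C21 | intermediate
17 | enol triflate: C8(CH3)=C9–OSO2CF3, C5=C6, C4–OSiEt3 (1R,4R) | CC(C)[C@]1(O[Si](CC)(CC)CC)CC[C@]2(C)CC(OS(=O)(=O)C(F)(F)F)=C(C)CC=C21 | intermediate
18 | C6 borane of 19 (BH2 in place of OH) | CC(C)[C@]1(O[Si](CC)(CC)CC)CC[C@]2(C)CC(OS(=O)(=O)C(F)(F)F)=C(C)C[C@H](B)[C@H]21 | intermediate
19 | C6 alcohol: trans-fused, 6-OH, C4–OSiEt3, C8(CH3)=C9–OSO2CF3 (1R,4R,5S,6S) | CC(C)[C@]1(O[Si](CC)(CC)CC)CC[C@]2(C)CC(OS(=O)(=O)C(F)(F)F)=C(C)C[C@H](O)[C@H]21 | intermediate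
20 | 4,6-diol enol triflate (1R,4R,5S,6S) | CC(C)[C@]1(O)CC[C@]2(C)CC(OS(=O)(=O)C(F)(F)F)=C(C)C[C@H](O)[C@H]21 | intermediate
21 | (3R,3aS,4S,8aR)-6,8a-dimethyl-3-(propan-2-yl)-1,2,3,3a,4,5,8,8a-octahydroazulene-3,4-diol (4,6-diol, C8=C9) | CC(C)[C@]1(O)CC[C@]2(C)CC=C(C)C[C@H](O)[C@H]21 | intermediate
22 | 8,9-epoxide of 21, oxygen on the upper face (1R,4R,5S,6S,8R,9S) | CC(C)[C@]1(O)CC[C@]2(C)C[C@@H]3O[C@]3(C)C[C@H](O)[C@H]21 | intermediate
23 | 4-(benzyloxy)benzoyl chloride | O=C(Cl)c1ccc(OCc2ccccc2)cc1 | starting material
24 | 6-O-[4-(benzyloxy)benzoyl] derivative of 22 (1R,4R,5S,6S,8R,9S) | CC(C)[C@]1(O)CC[C@]2(C)C[C@@H]3O[C@]3(C)C[C@H](OC(=O)c4ccc(OCc5ccccc5)cc4)[C@H]21 | intermediate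
25 | benzyl ether of the target (1R,4R,5S,6S,8S,9S) | CC(C)[C@]1(O)CC[C@]2(C)C[C@H](O)[C@@](C)(O)C[C@H](OC(=O)c3ccc(OCc4ccccc4)cc3)[C@H]21 | intermediate
26 | (3R,3aS,4S,6S,7S,8aR)-3,6,7-trihydroxy-6,8a-dimethyl-3-(propan-2-yl)decahydroazulen-4-yl 4-hydroxybenzoate | CC(C)[C@]1(O)CC[C@]2(C)C[C@H](O)[C@@](C)(O)C[C@H](OC(=O)c3ccc(O)cc3)[C@H]21 | target

## Step count and least certain steps

Total step count: 16. Longest linear sequence: 16 steps (1 to 26); 23 is purchased.

Step 7 (key step). The most likely failure is acid-triggered migration of the exocyclic double bond of 12 into the oxolane ring, or heterolysis of the C6–O bond, during the long heating that the fully substituted C1 terminus demands; either process destroys the allyl vinyl ether before it rearranges. Fallback: 12 would be treated with i-Bu3Al in CH2Cl2 at −78 °C to rt. Coordination of aluminium to the enol ether oxygen accelerates the [3,3] shift at low temperature, and the aluminium-bound ketone is reduced in the flask by hydride transfer from an isobutyl group to give the cyclohept-4-enol F1 (C9 epimers). Dess–Martin periodinane would oxidise it, and the route is rejoined at 13.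

Step 10. The most likely failure is poor facial selectivity, that is delivery of borane from the lower face, because the C4 isopropyl group on the upper face partly offsets the shielding by C1–CH3 and O-4; this would give the cis-fused C5/C6 epimer. Fallback: starting again from 17, the hydroboration mixture would be oxidised with Dess–Martin periodinane to the C6 ketone F2. Its C5 centre would be equilibrated through the enol (DBU, CH2Cl2) toward the trans-fused ketone, the expected but unconfirmed thermodynamic isomer, while O-4 is still silylated so that retro-aldol cleavage cannot occur. HF·pyridine would then free the β-hydroxy ketone F3, and Me4NBH(OAc)3 in MeCN/AcOH (hydroxyl-directed reduction, hydride delivered from the O-4 face) would give 20, where the route is rejoined.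

Step 9. The most likely failure is incomplete enolate equilibration, or a small thermodynamic preference, so that part of the material is triflated toward C10. Fallback: from 13, the kinetic enolate 14 would be treated with Me2N=CH2 I (Eschenmoser's salt) to give the Mannich base F4. Quaternisation with MeI and elimination with NaHCO3 would give the 8-methylidene ketone F5. Conjugate reduction with LiBH(s-Bu)3 at −78 °C would then generate enolate 16 regiospecifically, and PhNTf2 would return 17.

Step 3. The most likely failure is erosion of facial selectivity through mismatched double diastereoselection with the neighbouring C4 centre, or sluggish addition to the hindered enal; any C6 epimer becomes the C1 epimer in step 7. Fallback: from 5, CH2=CHCH2MgBr would give the alcohol F6 as a C6 mixture and Dess–Martin periodinane the β,γ-unsaturated ketone F7. Corey–Bakshi–Shibata reduction with the (R)-B-methyl oxazaborolidine and catecholborane at −78 °C, which leaves the alkenes alone, would give the (S)-alcohol 7.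

Step 2. The most likely failure is β-elimination of triethylsilanolate from the aldehyde enamine of 4, in which the C4 oxygen is β to the aldehyde, in competition with ring closure. Fallback: from 1, ozonolysis of the unprotected alcohol (O3; Me2S) would give the hydroxy keto aldehyde F8, which rests largely as its cyclic hemiketal and carries a poorer leaving group. Piperidinium acetate would close it to the hydroxy enal F9, and Et3SiOTf with 2,6-lutidine would then silylate the tertiary alcohol to rejoin the route at 5.

## Further compounds

F1 | step 7 | cyclohept-4-enol from reductive Claisen ring expansion (13 with C9–OH; C9 epimers) | CC(C)[C@]1(O[Si](CC)(CC)CC)CC[C@]2(C)CC(O)CCC=C21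
F2 | step 10 | trans-fused C6 ketone with C4–OSiEt3 and C8(CH3)=C9–OSO2CF3 | CC(C)[C@]1(O[Si](CC)(CC)CC)CC[C@]2(C)CC(OS(=O)(=O)C(F)(F)F)=C(C)CC(=O)[C@H]21
F3 | step 10 | 4-hydroxy C6 ketone (F2 without the silyl group) | CC(C)[C@]1(O)CC[C@]2(C)CC(OS(=O)(=O)C(F)(F)F)=C(C)CC(=O)[C@H]21
F4 | step 9 | 8-(dimethylaminomethyl) ketone (Mannich base of 13; C8 epimers) | CC(C)[C@]1(O[Si](CC)(CC)CC)CC[C@]2(C)CC(=O)C(CN(C)C)CC=C21
F5 | step 9 | 8-methylidene ketone | CC(C)[C@]1(O[Si](CC)(CC)CC)CC[C@]2(C)CC(=O)C(=C)CC=C21
F6 | step 3 | 1-[(5R)-2-methyl-5-(propan-2-yl)-5-(triethylsilyloxy)cyclopent-1-en-1-yl]but-3-en-1-ol (C1 epimers) | CC(C)[C@]1(O[Si](CC)(CC)CC)CCC(C)=C1C(O)CC=C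
F7 | step 3 | 1-[(5R)-2-methyl-5-(propan-2-yl)-5-(triethylsilyloxy)cyclopent-1-en-1-yl]but-3-en-1-one | CC(C)[C@]1(O[Si](CC)(CC)CC)CCC(C)=C1C(=O)CC=C
F8 | step 2 | (3S)-3-hydroxy-6-oxo-3-(propan-2-yl)heptanal (open form) | CC(C)[C@@](O)(CC=O)CCC(C)=O
F9 | step 2 | (5R)-5-hydroxy-2-methyl-5-(propan-2-yl)cyclopent-1-ene-1-carbaldehyde | CC(C)[C@]1(O)CCC(C)=C1C=O
A1 | alternative 1 | 5-methoxy-6-methyl-3,8a-dihydroazulen-1(2H)-one | O=C1CCC2=CC(OC)=C(C)C=C[C@H]12
A2 | alternative 1 | 1-diazo-4-(3-methoxy-4-methylphenyl)butan-2-one | COc1cc(CCC(=O)C=[N+]=[N-])ccc1C
A3 | alternative 2 | trans-fused 4-hydroxy-1-methyl-4-(propan-2-yl)hydroazulen-6-one (target locants) | CC(C)[C@]1(O)CC[C@]2(C)CCCCC(=O)[C@H]21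
A4 | alternative 2 | 3-(4-methyl-3-oxopentyl)cyclohept-2-en-1-one | CC(C)C(=O)CCC1=CC(=O)CCCC1
A5 | alternative 3 | hydroazulene diene with C9 tert-butyldimethylsilyl enol ether, C5=C6, C1 and C4 set | CC(C)[C@]1(O)CC[C@]2(C)C=C(O[Si](C)(C)C(C)(C)C)CCC=C21
A6 | alternative 3 | (3R)-7-[1-(tert-butyldimethylsilyloxy)cyclopropyl]-6-methyl-3-(propan-2-yl)hept-6-en-1-yn-3-ol | CC(C)[C@@](O)(C#C)CCC(C)=CC1(O[Si](C)(C)C(C)(C)C)CC1
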